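**Retrosynthetic overview**
- The target hydroperoxide comes from a singlet-oxygen ene reaction on the C7=C8 alkene of the 11,12-epoxy-4-hydroxy-cembr-7-en-16,3-olide (last step).
- That bicycle comes from an acyclic keto aldehyde thioester: a C3–C4 pinacol coupling closes the 14-membered ring, then the C3 alkoxide closes the δ-lactone in the same flask.
- The keto aldehyde thioester comes from an epoxy enal and a propionate ketene S,O-acetal by iminium-catalysed Mukaiyama–Michael addition (sets C1 and C15).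
- The epoxy enal comes from an epoxy alcohol by C13–C14 allylation of its triflate (new boron-ate coupling) and cross-metathesis with crotonaldehyde.
- The epoxy alcohol comes from (E)-geranylacetone by SeO2 allylic oxidation and Sharpless epoxidation (sets C11 and C12; the epoxide is the first ring formed).

Assumption: cembrane numbering is used for locants (ring C1–C14; C15 carries C16 = carbonyl and C17 = methyl; methyls C18, C19, C20 sit on C4, C8, C12), and (E)-geranylacetone is bought as the single E isomer.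

**Route**

Step 1
Reactants: 1 (5E)-6,10-dimethylundeca-5,9-dien-2-one ((E)-geranylacetone)
Product: 2 (5E,9E)-11-hydroxy-6,10-dimethylundeca-5,9-dien-2-one
Conditions: SeO2 (0.3 equiv), tBuOOH (3 equiv), salicylic acid (0.1 equiv), CH2Cl2, 0 °C to rt
Reagents that add atoms: tert-butyl hydroperoxide (CC(C)(C)OO)
Why: Catalytic SeO2 allylic oxidation (ene reaction then [2,3]-shift) hydroxylates the E-methyl of the terminal trisubstituted alkene selectively, and no stereocenter is formed.

Step 2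
Reactants: 2 (5E,9E)-11-hydroxy-6,10-dimethylundeca-5,9-dien-2-one
Product: 3 (5E)-8-[(2S,3S)-3-(hydroxymethyl)-3-methyloxiran-2-yl]-6-methyloct-5-en-2-one
Conditions: Ti(OiPr)4 (10 mol%), L-(+)-diethyl tartrate (12 mol%), tBuOOH (2 equiv), 4 Å MS, CH2Cl2, −20 °C
Reagents that add atoms: tert-butyl hydroperoxide (CC(C)(C)OO)
Why: Sharpless asymmetric epoxidation delivers oxygen only to the allylic-alcohol alkene (C11=C12) and leaves C7=C8 alone, and the L-(+)-tartrate titanium catalyst sets the first stereocenters as (11S,12S).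

Step 3
Reactants: 3 (5E)-8-[(2S,3S)-3-(hydroxymethyl)-3-methyloxiran-2-yl]-6-methyloct-5-en-2-one; 4 allylboronic acid pinacol ester
Product: 6 (5E)-8-[(2S,3S)-3-(but-3-en-1-yl)-3-methyloxiran-2-yl]-6-methyloct-5-en-2-one, via epoxy triflate 5 (not isolated)
Conditions: Tf2O (1.1 equiv), 2,6-lutidine (1.3 equiv), CH2Cl2, −78 °C; then Li[(allyl)(Ph)B(pin)] (1.5 equiv, from 4 + PhLi, THF, −78 °C), −78 to −20 °C
Reagents that add atoms: allylboronic acid pinacol ester 4 (C=CCB1OC(C)(C)C(C)(C)O1); trifluoromethanesulfonic anhydride (O=S(=O)(OS(=O)(=O)C(F)(F)F)C(F)(F)F, its CF3SO2 group is in 5 only)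
Why: Proposed new method: a lithium allyl(aryl)boronate ate complex is a non-basic, carbonyl-inert carbon nucleophile that should displace the primary triflate in an SN2 step through its γ-carbon (SE2′ at boron, expelling PhB(pin)), so the C13–C14 bond forms without touching the free methyl ketone or the trisubstituted epoxide and C11/C12 are retained; the closest known chemistry is the SE2′ trapping of allylboronate ate complexes by cationic carbon and heteroatom electrophiles and the cuprate displacement of 2,3-epoxy triflates.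

Step 4
Reactants: 6 (5E)-8-[(2S,3S)-3-(but-3-en-1-yl)-3-methyloxiran-2-yl]-6-methyloct-5-en-2-one; 7 crotonaldehyde ((2E)-but-2-enal)
Product: 8 (2E)-5-[(2S,3S)-2-methyl-3-[(3E)-3-methyl-7-oxooct-3-en-1-yl]oxiran-2-yl]pent-2-enal
Conditions: 7 (5 equiv), second-generation Hoveyda–Grubbs catalyst (5 mol%), CH2Cl2, 40 °C
Reagents that add atoms: crotonaldehyde 7 (C/C=C/C=O)
Why: In this olefin cross-metathesis only the monosubstituted alkene enters the catalytic cycle (the trisubstituted C7=C8 alkene is inert), and the conjugated enal forms as the E isomer.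

Step 5
Reactants: 9 propanoyl chloride; 10 propane-2-thiol
Product: 11 S-propan-2-yl propanethioate
Conditions: Et3N (1.2 equiv), CH2Cl2, 0 °C to rt
Reagents that add atoms: propane-2-thiol 10 (CC(C)S)
Why: Acyl substitution of the acid chloride by the thiol (thioesterification) is fast and clean, and no stereocenter is formed.

Step 6
Reactants: 11 S-propan-2-yl propanethioate
Product: 13 tert-butyl(dimethyl){[(1Z)-1-(propan-2-ylsulfanyl)prop-1-en-1-yl]oxy}silane, via lithium thioester enolate 12 (not isolated)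
Conditions: LiN(iPr)2, THF, −78 °C; then tBuMe2SiCl, DMPU, −78 °C to rt
Reagents that add atoms: tert-butyldimethylsilyl chloride (CC(C)(C)[Si](C)(C)Cl); lithium diisopropylamide ([Li+].CC(C)[N-]C(C)C, its lithium is in 12 only)
Why: Kinetic enolization puts the methyl cis to sulfur, and O-silylation (silyl ketene acetal formation) fixes this as the (Z)-ketene S,O-acetal.

Step 7
Reactants: 8 (2E)-5-[(2S,3S)-2-methyl-3-[(3E)-3-methyl-7-oxooct-3-en-1-yl]oxiran-2-yl]pent-2-enal; 13 tert-butyl(dimethyl){[(1Z)-1-(propan-2-ylsulfanyl)prop-1-en-1-yl]oxy}silane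
Product: 14 S-propan-2-yl (2S,3R)-2-methyl-5-[(2S,3S)-2-methyl-3-[(3E)-3-methyl-7-oxooct-3-en-1-yl]oxiran-2-yl]-3-(2-oxoethyl)pentanethioate
Conditions: 13 (2 equiv), (2S,5S)-5-benzyl-2-tert-butyl-3-methylimidazolidin-4-one·Cl3CCO2H (20 mol%), CH2Cl2, H2O (2 equiv), −78 °C
Reagents that add atoms: silyl ketene thioacetal 13 (C/C=C(\SC(C)C)O[Si](C)(C)C(C)(C)C)
Why: In this organocatalytic iminium-activated Mukaiyama–Michael addition the benzyl arm of the imidazolidinone shields one face of the E-iminium so the nucleophile adds to the exposed β-face to give (1R), and the (Z)-ketene thioacetal reacts through an open transition state to give the syn (15S) adduct, with the catalyst rather than the remote epoxide controlling both centres.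

Step 8
Reactants: 14 S-propan-2-yl (2S,3R)-2-methyl-5-[(2S,3S)-2-methyl-3-[(3E)-3-methyl-7-oxooct-3-en-1-yl]oxiran-2-yl]-3-(2-oxoethyl)pentanethioate
Product: 16 (1R,3R,4S,7E,11S,12S,15S)-11,12-epoxy-4-hydroxycembr-7-en-16,3-olide, via diol thioester 15 (not isolated)
Conditions: SmI2 (2.5 equiv), THF (0.003 M, slow addition of 14), −20 °C to rt; then DBU (0.3 equiv), rt
Reagents that add atoms: none
Why: SmI2 pinacol macrocyclization (ketyl–carbonyl coupling at high dilution, a ring-closing mode precedented for cembranoid keto aldehydes with low-valent titanium) should give the erythro (3R,4S) diol because both oxygens bind one trivalent samarium, and the C3 alkoxide then displaces the thioester (lactonization) to lock a chair δ-lactone whose C15 methyl, C1 and C3 substituents are all equatorial, which is also the thermodynamic C15 epimer.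

Step 9
Reactants: 16 (1R,3R,4S,7E,11S,12S,15S)-11,12-epoxy-4-hydroxycembr-7-en-16,3-olide
Product: 17 (1R,3R,4S,6E,8S,11S,12S,15S)-11,12-epoxy-8-hydroperoxy-4-hydroxycembr-6-en-16,3-olide
Conditions: O2, tetraphenylporphyrin (1 mol%), visible light, CH2Cl2, −20 °C
Reagents that add atoms: dioxygen (O=O)
Why: In the Schenck ene reaction of singlet oxygen the cis effect directs hydrogen abstraction to C6 on the disubstituted side of the E-trisubstituted alkene, giving the tertiary C8 hydroperoxide and a new 6E alkene, and attack on the exposed peripheral face of the macrocyclic alkene is relied on to set (8S).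

**Compound list**

1 | (5E)-6,10-dimethylundeca-5,9-dien-2-one ((E)-geranylacetone) | CC(C)=CCC/C(C)=C/CCC(C)=O | starting material
2 | (5E,9E)-11-hydroxy-6,10-dimethylundeca-5,9-dien-2-one | OC/C(C)=C/CC/C(C)=C/CCC(C)=O | intermediate
3 | (5E)-8-[(2S,3S)-3-(hydroxymethyl)-3-methyloxiran-2-yl]-6-methyloct-5-en-2-one | OC[C@]1(C)O[C@H]1CC/C(C)=C/CCC(C)=O | intermediate
4 | allylboronic acid pinacol ester (2-allyl-4,4,5,5-tetramethyl-1,3,2-dioxaborolane) | C=CCB1OC(C)(C)C(C)(C)O1 | starting material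
5 | [(2S,3S)-2-methyl-3-[(3E)-3-methyl-7-oxooct-3-en-1-yl]oxiran-2-yl]methyl trifluoromethanesulfonate | O=S(=O)(OC[C@]1(C)O[C@H]1CC/C(C)=C/CCC(C)=O)C(F)(F)F | intermediate
6 | (5E)-8-[(2S,3S)-3-(but-3-en-1-yl)-3-methyloxiran-2-yl]-6-methyloct-5-en-2-one | C=CCC[C@]1(C)O[C@H]1CC/C(C)=C/CCC(C)=O | intermediate
7 | crotonaldehyde ((2E)-but-2-enal) | C/C=C/C=O | starting material
8 | (2E)-5-[(2S,3S)-2-methyl-3-[(3E)-3-methyl-7-oxooct-3-en-1-yl]oxiran-2-yl]pent-2-enal | O=C/C=C/CC[C@]1(C)O[C@H]1CC/C(C)=C/CCC(C)=O | intermediate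
9 | propanoyl chloride | CCC(=O)Cl | starting material
10 | propane-2-thiol | CC(C)S | starting material
11 | S-propan-2-yl propanethioate | CCC(=O)SC(C)C | intermediate
12 | lithium (1Z)-1-(propan-2-ylsulfanyl)prop-1-en-1-olate | C/C=C(\SC(C)C)[O-].[Li+] | intermediate
13 | tert-butyl(dimethyl){[(1Z)-1-(propan-2-ylsulfanyl)prop-1-en-1-yl]oxy}silane | C/C=C(\SC(C)C)O[Si](C)(C)C(C)(C)C | intermediate
14 | S-propan-2-yl (2S,3R)-2-methyl-5-[(2S,3S)-2-methyl-3-[(3E)-3-methyl-7-oxooct-3-en-1-yl]oxiran-2-yl]-3-(2-oxoethyl)pentanethioate | C[C@H](C(=O)SC(C)C)[C@@H](CC=O)CC[C@]1(C)O[C@H]1CC/C(C)=C/CCC(C)=O | intermediate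
15 | S-propan-2-yl (1R,3R,4S,7E,11S,12S,15S)-11,12-epoxy-3,4-dihydroxycembr-7-en-16-thioate | CC(C)SC(=O)[C@@H](C)[C@@H]1CC[C@]2(C)O[C@H]2CC/C(C)=C/CC[C@](C)(O)[C@H](O)C1 | intermediate
16 | (1R,3R,4S,7E,11S,12S,15S)-11,12-epoxy-4-hydroxycembr-7-en-16,3-olide | C[C@@H]1C(=O)O[C@@H]2C[C@H]1CC[C@]1(C)O[C@H]1CC/C(C)=C/CC[C@]2(C)O | intermediate
17 | (1R,3R,4S,6E,8S,11S,12S,15S)-11,12-epoxy-8-hydroperoxy-4-hydroxycembr-6-en-16,3-olide | C[C@@H]1C(=O)O[C@@H]2C[C@H]1CC[C@]1(C)O[C@H]1CC[C@](C)(OO)/C=C/C[C@]2(C)O | target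

**Step count**

Total: 9 steps (steps 5 and 6 prepare reagent 13). Longest linear sequence: 7 steps (1 → 2 → 3 → 6 → 8 → 14 → 16 → 17).

**Three steps most likely to fail, with fallbacks**

Step 3 (the proposed new boron-ate allylation). The triflate carbon sits next to a fully substituted epoxide carbon, so displacement may be slow, and allyl transfer to the free ketone cannot be excluded. The fallback uses known chemistry, sets out from 1 and comes back at 6, and costs two extra steps. Compound 1 is ketalized (ethylene glycol, pyridinium p-toluenesulfonate, benzene, reflux) to 2-[(3E)-4,8-dimethylnona-3,7-dien-1-yl]-2-methyl-1,3-dioxolane F1. SeO2/tBuOOH oxidation as in step 1 gives (2E,6E)-2,6-dimethyl-9-(2-methyl-1,3-dioxolan-2-yl)nona-2,6-dien-1-ol F2. Sharpless epoxidation as in step 2 gives [(2S,3S)-2-methyl-3-[(3E)-3-methyl-6-(2-methyl-1,3-dioxolan-2-yl)hex-3-en-1-yl]oxiran-2-yl]methanol F3. Tf2O and 2,6-lutidine at −78 °C give the corresponding trifluoromethanesulfonate F4, which is not isolated and is treated with allylMgBr and CuI (10 mol%) in THF at −78 °C to give 2-[(3E)-6-[(2S,3S)-3-(but-3-en-1-yl)-3-methyloxiran-2-yl]-4-methylhex-3-en-1-yl]-2-methyl-1,3-dioxolane F5. Mild hydrolysis (pyridinium p-toluenesulfonate, acetone/H2O, 40 °C) then returns 6.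

Step 8 (pinacol macrocyclization). Ring closure competes with simple reduction and oligomerization, and the erythro/threo ratio at C3/C4 and the sense relative to C1 are only substrate-controlled. The fallback decouples C3 from the C–C bond formation; it sets out from 14 and comes back at 16. The SmI2 reaction is quenched cold without DBU so that diol thioester 15 is isolated as obtained. Its secondary C3 carbinol is oxidized (SO3·pyridine, DMSO, iPr2NEt) to S-propan-2-yl (1R,4S,7E,11S,12S,15S)-11,12-epoxy-4-hydroxy-3-oxocembr-7-en-16-thioate F6, at which stage the C4 epimers are separated. Chelation-controlled reduction with Zn(BH4)2 (Et2O, −20 °C; hydride delivered to the zinc chelate of the α-hydroxy ketone) gives the erythro (3R,4S) diol 15, and DBU then closes the lactone to 16.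

Step 9 (Schenck ene reaction). Hydrogen abstraction from the C19 methyl would give the C7 hydroperoxide with an exocyclic alkene, and facial selectivity on the macrocycle is not guaranteed. The fallback is regiospecific by construction; it sets out from 16 and comes back at 17.
- The C4 hydroxyl is trifluoroacetylated (trifluoroacetic anhydride, pyridine) so that it cannot capture a bromonium ion, giving (1R,3R,4S,7E,11S,12S,15S)-11,12-epoxy-4-(trifluoroacetoxy)cembr-7-en-16,3-olide F7.
- Bromohydroperoxidation (1,3-dibromo-5,5-dimethylhydantoin, anhydrous H2O2, Et2O, −40 °C) adds anti and Markovnikov to give (1R,3R,4S,7R,8S,11S,12S,15S)-7-bromo-11,12-epoxy-8-hydroperoxy-4-(trifluoroacetoxy)cembran-16,3-olide F8.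
- The hydroperoxide is masked with 2-methoxypropene and pyridinium p-toluenesulfonate as (1R,3R,4S,7R,8S,11S,12S,15S)-7-bromo-11,12-epoxy-8-[(2-methoxypropan-2-yl)peroxy]-4-(trifluoroacetoxy)cembran-16,3-olide F9.
- E2 elimination with DBU (toluene, 60 °C) can only go toward C6 and gives (1R,3R,4S,6E,8S,11S,12S,15S)-11,12-epoxy-8-[(2-methoxypropan-2-yl)peroxy]-4-(trifluoroacetoxy)cembr-6-en-16,3-olide F10.
- Aqueous acetic acid in THF, then NaHCO3 in methanol, release 17.

Further compounds

F1 | step 3 | 2-[(3E)-4,8-dimethylnona-3,7-dien-1-yl]-2-methyl-1,3-dioxolane | CC(C)=CCC/C(C)=C/CCC1(C)OCCO1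
F2 | step 3 | (2E,6E)-2,6-dimethyl-9-(2-methyl-1,3-dioxolan-2-yl)nona-2,6-dien-1-ol | OC/C(C)=C/CC/C(C)=C/CCC1(C)OCCO1
F3 | step 3 | [(2S,3S)-2-methyl-3-[(3E)-3-methyl-6-(2-methyl-1,3-dioxolan-2-yl)hex-3-en-1-yl]oxiran-2-yl]methanol | OC[C@]1(C)O[C@H]1CC/C(C)=C/CCC1(C)OCCO1
F4 | step 3 | [(2S,3S)-2-methyl-3-[(3E)-3-methyl-6-(2-methyl-1,3-dioxolan-2-yl)hex-3-en-1-yl]oxiran-2-yl]methyl trifluoromethanesulfonate | O=S(=O)(OC[C@]1(C)O[C@H]1CC/C(C)=C/CCC1(C)OCCO1)C(F)(F)F
F5 | step 3 | 2-[(3E)-6-[(2S,3S)-3-(but-3-en-1-yl)-3-methyloxiran-2-yl]-4-methylhex-3-en-1-yl]-2-methyl-1,3-dioxolane | C=CCC[C@]1(C)O[C@H]1CC/C(C)=C/CCC1(C)OCCO1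
F6 | step 8 | S-propan-2-yl (1R,4S,7E,11S,12S,15S)-11,12-epoxy-4-hydroxy-3-oxocembr-7-en-16-thioate | CC(C)SC(=O)[C@@H](C)[C@@H]1CC[C@]2(C)O[C@H]2CC/C(C)=C/CC[C@](C)(O)C(=O)C1
F7 | step 9 | (1R,3R,4S,7E,11S,12S,15S)-11,12-epoxy-4-(trifluoroacetoxy)cembr-7-en-16,3-olide | C[C@@H]1C(=O)O[C@@H]2C[C@H]1CC[C@]1(C)O[C@H]1CC/C(C)=C/CC[C@]2(C)OC(=O)C(F)(F)F
F8 | step 9 | (1R,3R,4S,7R,8S,11S,12S,15S)-7-bromo-11,12-epoxy-8-hydroperoxy-4-(trifluoroacetoxy)cembran-16,3-olide | C[C@@H]1C(=O)O[C@@H]2C[C@H]1CC[C@]1(C)O[C@H]1CC[C@](C)(OO)[C@H](Br)CC[C@]2(C)OC(=O)C(F)(F)F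
F9 | step 9 | (1R,3R,4S,7R,8S,11S,12S,15S)-7-bromo-11,12-epoxy-8-[(2-methoxypropan-2-yl)peroxy]-4-(trifluoroacetoxy)cembran-16,3-olide | C[C@@H]1C(=O)O[C@@H]2C[C@H]1CC[C@]1(C)O[C@H]1CC[C@](C)(OOC(C)(C)OC)[C@H](Br)CC[C@]2(C)OC(=O)C(F)(F)F
F10 | step 9 | (1R,3R,4S,6E,8S,11S,12S,15S)-11,12-epoxy-8-[(2-methoxypropan-2-yl)peroxy]-4-(trifluoroacetoxy)cembr-6-en-16,3-olide | C[C@@H]1C(=O)O[C@@H]2C[C@H]1CC[C@]1(C)O[C@H]1CC[C@](C)(OOC(C)(C)OC)/C=C/C[C@]2(C)OC(=O)C(F)(F)F
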